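TBS = tert-butyldimethylsilyl throughout. Oxane numbering of the target: O1, C2 (aryl), C3 (cinnamyl), C4, C5 (carbinol arm), C6.

## Analysis of the target

The target is a monocyclic oxane carrying a 4-hydroxyphenyl group on C2, an (E)-3-(4-hydroxyphenyl)prop-2-enyl (cinnamyl) chain on C3 and a hydroxy(4-hydroxyphenyl)methyl arm on C5; C4 and C6 are methylenes. It has four stereocentres, C2 (R), C3 (S), C5 (R) and the exocyclic carbinol carbon (R), and the three ring substituents are all cis. An all-cis 2,3,5-trisubstituted oxane cannot hold all three groups equatorial (either the C2 aryl is axial or the C3 and C5 arms are 1,3-diaxial), whereas the C2 epimer would be all-equatorial. The ring configuration is therefore not the thermodynamic one and has to be set under geometric or kinetic control and never allowed to equilibrate. The sensitive groups are the three phenols, the p-hydroxybenzylic ether at C2 and the p-hydroxybenzylic alcohol (both ionise readily with acid), and the electron-rich E styrene, which is vulnerable to acid, oxidants and boranes. The difficulty is the cis 1,3 relation of C3 and C5 across an unfunctionalised C4, combined with a cis C2/C3 relation that runs against ring thermodynamics and a carbinol centre with no neighbouring heteroatom to direct it. The plan rests on the fact that C3, C4, C5, the carbinol carbon and the CH2 and first CH of the cinnamyl chain are six contiguous carbons. If the carbinol carbon and that CH are joined by a double bond they form a 1-aryl cyclohexene in which the future C2 and C6 sit as cis 1,3 substituents, and cleavage of that alkene returns an aroyl group on C5 and a CH2CHO arm on C3.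

## Retrosynthetic reasoning

**23 ⇒ 22 ⇒ 21 + 6.** The last bonds cut are the two aryl O–Si bonds of 22 and, before that, the aryl–alkenyl bond of the styrene, which leads to alkenyl iodide 21 and boronic acid 6. Cutting here keeps the acid-, oxidant- and borane-sensitive p-hydroxystyrene out of the route until the penultimate step and stores the E geometry in an alkenyl iodide. The forward Suzuki–Miyaura coupling has to proceed with retention, and the final desilylation has to be non-acidic. Boronic acid 6 is already needed for the diene, so no new building block is introduced.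

**21 ⇒ 20 ⇒ 19.** The carbinol C–H bond is traced back to aryl ketone 20 (oxazaborolidine-catalysed reduction), and the CH=CHI unit to aldehyde 19 (Takai–Utimoto iodo-olefination). In 19 and 20 the C5 centre is α to the aroyl group and its all-cis arrangement is the less stable one, so nothing basic may touch these compounds. This is why a chromium-based olefination is preferred over a sulfone or phosphonate carbanion, whose benzylic variants are also the less E-selective way round. The ketone is reduced before the basic coupling step, which also means that borane never meets the styrene.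

**19 ⇒ 17.** The ketone carbon and the aldehyde carbon of 19 are reconnected as a C=C bond, giving the 2,6-diaryl-3-oxabicyclo[3.3.1]non-6-ene 17. This is the central simplification. The cyclohexene ties C3 and C5 together, so their cis relation is a ring constraint, and both carbons emerge from the cleavage at the oxidation levels the endgame needs. The forward ozonolysis has to cleave the one trisubstituted aryl alkene selectively in the presence of two silyloxyarenes.

**17 ⇒ 15.** The O1–C2 bond and the C2–H bond are cut together (reductive etherification), giving aryl ketone 15 with the C6 oxygen as its silyl ether. The C2 centre is set here because in the bicycle its required configuration (aryl equatorial on the oxane chair, cis to the bridge carbon on C3) is both the product of axial hydride delivery and the more stable epimer. In the free oxane it would be the less stable one. The forward step needs the two 1,3-cis arms of the cyclohexene to meet, which their cis relation and the allylic 1,2-strain next to the aryl group allow.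

**15 ⇒ 12 + 14; 12 ⇒ 11.** The C2–aryl bond is cut to Weinreb amide 12 and arylmagnesium bromide 14 (made from bromide 13). The amide route stops cleanly at the ketone and does not enolise the α-centre. Amide 12 comes from imide 11 by exchange of the auxiliary, which is recovered as 9.

**11 ⇒ 10 + 8.** The two ring bonds of the cyclohexene that correspond to C3–CH2(cinnamyl) and C4–C5 are cut in a retro-Diels–Alder sense, giving acrylimide 10 and aryl diene 8. Both ring centres and the whole carbocycle are formed in one step. The forward reaction must bond the acrylate β-carbon to the CH2OSi-bearing diene terminus, go through the endo transition state, and take place on one face of the chelated acrylimide.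

**8 ⇒ 7 ⇒ 5 + 6; 5 ⇒ 3 ⇒ 1 + 2; 10 ⇒ 9.** The diene needs the aryl group cis to the CH2O group, so that CH2O is the outside substituent of the s-cis diene. This geometry follows from hydroxyl-directed trans-hydroalumination and iodination of enynol 3, which puts iodine cis to CH2OH in 5, and from arylation of 5 with retention. Introducing the vinyl group first (1 + 2) and the aryl group second is what gives the right isomer; the reverse order would give the wrong one. Acrylimide 10 is one acylation from 9.

## Alternatives that were turned down

**Alternative 1:** The disconnection is O1–C2, with the oxane closed by strain release of a donor–acceptor cyclopropane. In the forward step Sc(OTf)3 binds the geminal diester and the C6 hydroxyl opens the cis aryl cyclopropane at the aryl-bearing carbon with inversion. This gives A1, dimethyl 2-{all-cis-2-[4-(TBSO)phenyl]-5-[(TBSO)(4-TBSO-phenyl)methyl]oxan-3-yl}malonate.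
- For it: the C2 configuration is relayed stereospecifically from the cyclopropane, the carbinol is already in place and protected, and the ring is made without a temporary carbocycle. On these points it is stronger than the chosen route, which needs a late reagent-controlled ketone reduction and a sacrificial ring.
- Against it: the p-silyloxyphenyl donor pushes the opening towards a free benzylic cation. Inversion is then lost and the ring closes to the more stable 2,3-trans oxane, the opposite of what is needed. The same Lewis acid can ionise the doubly benzylic silyl ether. The substrate needs three stereocentres (cyclopropane, C5, carbinol) assembled on an open chain. The malonate still has to be cut down to CH2CH=CHAr by decarboxylation, reduction and olefination.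
- Comparison: the chosen strategy sets C2 in a bicycle where kinetic and thermodynamic preferences coincide, and it delivers the C3 arm as CH2CHO directly.

**Alternative 2:** The disconnection is C2–C3 and O1–C6, an oxa-Diels–Alder reaction of the protected 4-hydroxybenzaldehyde with an oxygenated diene. The forward step uses the tridentate Schiff-base CrCl complex (trivalent chromium; ligand from cis-1-amino-2-indanol and 3-(1-adamantyl)-5-methylsalicylaldehyde). After acidic work-up it gives A2, cis-2-[4-(TBSO)phenyl]-5-(benzyloxymethyl)-3-[2-(TBSO)ethyl]-2,3-dihydro-4H-pyran-4-one.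
- For it: it is catalytic and convergent, and it sets the cis C2/C3 pair and two ring bonds in one step without an auxiliary. On catalyst economy and directness to the heterocycle it is stronger.
- Against it: A2 carries a C4 carbonyl and a C5=C6 enol ether that the target lacks. The C4 oxygen must be removed in several steps, and C5 must be set by face-selective saturation while C3 and C5 both sit α to the ketone and can epimerise to the wrong isomers. An electron-rich aryl aldehyde is a poor heterodienophile, and the fully substituted diene of defined geometry is laborious to make. The C5 arm arrives as CH2OBn, so debenzylation (in conflict with the benzylic C2–O bond), oxidation, aryl addition and carbinol control are all still to come.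
- Comparison: the chosen route brings every ring carbon in at its final oxidation level and makes the C3/C5 relation in a concerted step.

**Alternative 3:** The disconnection is O1–C6 as a hemiacetal, an Achmatowicz ring expansion of a 2-furyl aryl carbinol. The forward step is oxidation with N-bromosuccinimide and NaHCO3 in aqueous THF. It gives A3, 2-[4-(TBSO)phenyl]-6-hydroxy-5-[(triisopropylsilyloxy)methyl]-2H-pyran-3(6H)-one as a mixture of C6 anomers.
- For it: the feedstock is cheap, the ring expansion is robust and scalable, and C2 comes from an early catalytic asymmetric ketone reduction. On material cost and scale it is stronger.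
- Against it: A3 has a ketone at C3, where the target needs a carbon branch, an enone and a lactol. The C3 branch must come from olefination, and C3 and C5 must then be set together by hydrogenation from the face opposite the C2 aryl. That hydrogenation endangers the benzylic C2–O bond and excludes the cinnamyl alkene until later. C2–H in A3 is benzylic and α to the ketone, so it can racemise. The lactol reduction needs acidic silane conditions next to an ionisable C2.
- Comparison: the chosen route fixes the cis C3/C5 relation by cycloaddition and not by a double hydrogenation, and it needs fewer redox corrections.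

Key step: step 6

Remark (assumption on the chemistry): aryl bromide 13 and the THF solution of vinyl bromide 2 are taken as commercial; the target is read as the all-cis (2R,3S,5R) oxane with an (R) carbinol and an E alkene.

## Route

Step 1
Reactants: 1 prop-2-yn-1-ol (propargyl alcohol); 2 bromoethene (vinyl bromide)
Product: 3 pent-4-en-2-yn-1-ol
Conditions: Pd(PPh3)2Cl2 (2 mol %), CuI (4 mol %), i-Pr2NH, THF, 0 °C → rt
Reagents that add atoms: none
Why: Sonogashira coupling of a terminal alkyne with a vinyl halide; the free hydroxyl is tolerated and no stereocentre is involved.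

Step 2
Reactants: 3 pent-4-en-2-yn-1-ol
Product: 5 (2Z)-3-iodopenta-2,4-dien-1-ol, via cyclic sodium alkenylalanate 4 (not isolated)
Conditions: NaAlH2(OCH2CH2OCH3)2, THF, 0 °C → rt; then I2, THF, −78 → 0 °C; aq. Na2S2O3
Reagents that add atoms: iodine, II
Why: Hydroxyl-directed trans-hydroalumination of a propargylic alcohol followed by iodinolysis. The alkoxyaluminium hydride delivers hydride to C2 and places aluminium on C3 in the five-membered chelate 4, so iodine replaces aluminium with retention and ends up cis to CH2OH (Z), leaving the vinyl group trans to CH2OH.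

Step 3
Reactants: 5 (2Z)-3-iodopenta-2,4-dien-1-ol; 6 4-hydroxyphenylboronic acid
Product: 7 (2Z)-3-(4-hydroxyphenyl)penta-2,4-dien-1-ol
Conditions: Pd(PPh3)4 (5 mol %), K2CO3, THF/H2O, 40 °C
Reagents that add atoms: none
Why: Suzuki–Miyaura coupling, which goes with retention at the alkenyl iodide, so the aryl group takes the place of iodine, cis to CH2OH. The free phenol is tolerated as its phenoxide under aqueous carbonate.

Step 4
Reactants: 7 (2Z)-3-(4-hydroxyphenyl)penta-2,4-dien-1-ol
Product: 8 tert-butyl({(2Z)-3-[4-(TBSO)phenyl]penta-2,4-dien-1-yl}oxy)dimethylsilane (bis-TBS diene; aryl cis to CH2OTBS)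
Conditions: TBSCl (2.4 equiv), imidazole, DMF, 0 °C → rt
Reagents that add atoms: tert-butyldimethylsilyl chloride, CC(C)(C)[Si](C)(C)Cl
Why: Silylation of the phenol and the primary allylic alcohol, which does not affect the alkene geometry. The diene should be kept cold and used soon, since 2-aryl dienes dimerise.

Step 5
Reactants: 9 (S)-4-benzyl-1,3-oxazolidin-2-one
Product: 10 (S)-3-acryloyl-4-benzyl-1,3-oxazolidin-2-one
Conditions: acrylic acid, t-BuCOCl, Et3N, THF, −20 °C; then LiCl, 9, −20 °C → rt
Reagents that add atoms: acrylic acid, C=CC(=O)O
Why: N-Acylation of the oxazolidinone through the mixed pivalic anhydride with LiCl/Et3N activation, which avoids the polymerisation seen when acryloyl chloride meets a metalated oxazolidinone. The stereocentre is untouched.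

Step 6
Reactants: 10 (S)-3-acryloyl-4-benzyl-1,3-oxazolidin-2-one; 8 bis-TBS (Z)-diene
Product: 11 (4S)-4-benzyl-3-{[(1S,5S)-4-[4-(TBSO)phenyl]-5-[(TBSO)methyl]cyclohex-3-en-1-yl]carbonyl}-1,3-oxazolidin-2-one (acyl and CH2OTBS cis)
Conditions: Et2AlCl (1.4 equiv), CH2Cl2, −78 °C; 8 (1.3 equiv)
Reagents that add atoms: none
Why: Diels–Alder reaction under auxiliary control with Lewis-acid promotion. More than one equivalent of Et2AlCl should convert 10 into the cationic chelate in which aluminium bridges the two imide carbonyls, which locks the acryloyl unit s-cis and lowers its LUMO, and the s-cis diene 8 then adds in a concerted but asynchronous [4+2] cycloaddition. The closest known reaction type is the Et2AlCl-promoted cycloaddition of chiral N-acryloyl oxazolidinones with acyclic dienes such as isoprene and piperylene, and the regiochemical model is the behaviour of 1-alkyl-2-(p-alkoxyaryl) dienes such as 6-methoxy-1-vinyl-3,4-dihydronaphthalene. The cyclohexene is closed by this single suprafacial cycloaddition, which joins the acrylate α-carbon to the unsubstituted diene terminus (future C3–CH2) and the β-carbon to the CH2OSi-bearing terminus (future C4–C5). The regiochemistry rests on the p-silyloxyphenyl group on C3 of the diene, which stabilises positive charge at that carbon in the asynchronous transition state and so makes the adjacent substituted terminus bond first to the β-carbon, against the weaker opposite bias of the CH2OSi group. The stereocentre at C1 of 11 (future C3) is set by the auxiliary: the benzyl group covers the Cα-re face of the chelate and the diene adds to the Cα-si face. The stereocentre at C5 of 11 (future C5) is set relative to C1 by the endo transition state together with the diene geometry, because CH2OSi is the outside substituent (trans to the vinyl group) and therefore ends up cis to the acyl group. The step needs regio-, endo- and facial selectivity at once, secured by the aryl donor, the chelated imide and the benzyl group respectively.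

Step 7
Reactants: 11 Diels–Alder imide
Product: 12 (1S,5S)-4-[4-(TBSO)phenyl]-5-[(TBSO)methyl]-N-methoxy-N-methylcyclohex-3-ene-1-carboxamide
Conditions: MeNH(OMe)·HCl (3 equiv), AlMe3 (3 equiv), CH2Cl2, −10 °C → rt
Reagents that add atoms: N,O-dimethylhydroxylamine hydrochloride, Cl.CNOC
Why: Aluminium amide transamination of an N-acyl oxazolidinone to the Weinreb amide. The exocyclic carbonyl is attacked, the auxiliary 9 is released for reuse, and the non-basic conditions leave the α-stereocentre intact.

Step 8
Reactants: 12 Weinreb amide; 13 (4-bromophenoxy)(tert-butyl)dimethylsilane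
Product: 15 [4-(TBSO)phenyl]{(1S,5S)-4-[4-(TBSO)phenyl]-5-[(TBSO)methyl]cyclohex-3-en-1-yl}methanone, via arylmagnesium bromide 14 (not isolated)
Conditions: 13, Mg, THF, 40 °C; then 12, THF, 0 °C; aq. NH4Cl
Reagents that add atoms: none
Why: Grignard addition to a Weinreb amide. The chelated tetrahedral intermediate holds at the ketone stage and is not enolised, so neither over-addition nor epimerisation at C1 should occur; the aryl silyl ether is compatible with Grignard formation.

Step 9
Reactants: 15 aryl ketone
Product: 17 (1S,2R,5S)-2,6-bis[4-(TBSO)phenyl]-3-oxabicyclo[3.3.1]non-6-ene, via bicyclic oxocarbenium triflate 16 (not isolated)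
Conditions: Et3SiH (3 equiv), Me3SiOTf (0.5 equiv), CH2Cl2, −78 → −40 °C; Et3N quench
Reagents that add atoms: none
Why: Intramolecular silane reductive etherification of a ketone with a silyl ether. Me3SiOTf activates the aryl ketone, the silyl ether oxygen of the cis C5 arm adds 6-exo-trig with loss of its TBS group, and the bicyclic aryl-oxocarbenium ion 16 is reduced by Et3SiH. Hydride should arrive on the axial (exo) face of C2, away from the three-carbon alkene bridge, so the aryl group becomes equatorial on the oxane chair and cis to the bridge carbon on C1; this is the (2R) centre and also the more stable epimer in the bicycle.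

Step 10
Reactants: 17 bicyclic ether
Product: 19 2-{(2R,3R,5R)-5-[4-(TBSO)benzoyl]-2-[4-(TBSO)phenyl]oxan-3-yl}acetaldehyde, via secondary ozonide 18 (not isolated)
Conditions: O3, CH2Cl2, −78 °C (to first blue tinge); then PPh3, −78 °C → rt; used crude
Reagents that add atoms: ozone, [O-][O+]=O
Why: Ozonolysis with reductive work-up. The trisubstituted aryl alkene is the only C=C and should react far faster than the silyloxyarenes or the benzylic ether, and its cleavage opens the temporary ring to the aroyl group on C5 and the CH2CHO arm on C3 without touching a stereocentre. Neutral phosphine reduction of ozonide 18 avoids base, which matters because C5 is now α to a ketone.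

Step 11
Reactants: 19 keto aldehyde
Product: 20 [4-(TBSO)phenyl]{(3R,5R,6R)-6-[4-(TBSO)phenyl]-5-[(2E)-3-iodoprop-2-en-1-yl]oxan-3-yl}methanone
Conditions: CrCl2 (8 equiv), CHI3 (3 equiv), dioxane/THF (6:1), rt, dark
Reagents that add atoms: iodoform, IC(I)I
Why: Takai–Utimoto olefination. The geminal dichromium reagent from CHI3 and CrCl2 adds to aldehydes but not to ketones and is non-basic, so the C5 centre α to the aroyl group should not epimerise. It gives the E-alkenyl iodide preferentially, and dioxane as co-solvent is known to raise that preference.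

Step 12
Reactants: 20 alkenyl iodide ketone
Product: 21 (R)-[4-(TBSO)phenyl]{(3R,5R,6R)-6-[4-(TBSO)phenyl]-5-[(2E)-3-iodoprop-2-en-1-yl]oxan-3-yl}methanol
Conditions: 2-methyl-CBS-oxazaborolidine (0.5 equiv, enantiomer giving the (R)-carbinol), BH3·SMe2 (1.2 equiv), THF, −20 °C; MeOH quench
Reagents that add atoms: none
Why: Corey–Bakshi–Shibata reduction. With the aryl group as the large substituent, the chosen enantiomer of the oxazaborolidine–borane complex should deliver hydride to the face that gives the (R)-carbinol, under reagent control over the weakly biasing C5 centre. The alkenyl iodide is a poor hydroboration substrate, which is why borane is used before the styrene exists.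

Step 13
Reactants: 21 alkenyl iodide carbinol; 6 4-hydroxyphenylboronic acid
Product: 22 4-[(1E)-3-{(2R,3S,5R)-5-[(R)-hydroxy(4-TBSO-phenyl)methyl]-2-(4-TBSO-phenyl)oxan-3-yl}prop-1-en-1-yl]phenol
Conditions: Pd(PPh3)4 (5 mol %), K2CO3, THF/H2O, rt → 40 °C
Reagents that add atoms: none
Why: Suzuki–Miyaura coupling. Oxidative addition and reductive elimination both go with retention, so the E geometry of 21 is carried into the styrene. No epimerisable centre remains when base is present, and the aryl silyl ethers should tolerate the mild carbonate treatment (any loss is harmless before step 14).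

Step 14
Reactants: 22 bis-TBS ether
Product: 23 4-[(1E)-3-{(2R,3S,5R)-5-[(R)-hydroxy(4-hydroxyphenyl)methyl]-2-(4-hydroxyphenyl)oxan-3-yl}prop-1-en-1-yl]phenol (target, CNP0182155.1)
Conditions: Bu4NF (2.5 equiv), AcOH (2.5 equiv), THF, 0 °C
Reagents that add atoms: none
Why: Fluoride desilylation of aryl silyl ethers. Acetic acid-buffered fluoride cleaves the two aryl O–Si bonds at low temperature without acid, which would ionise the p-hydroxybenzylic C2–O and C–OH bonds, and without leaving free phenoxide at elevated temperature.

## Compound list

1 | prop-2-yn-1-ol | C#CCO | starting material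
2 | bromoethene (vinyl bromide) | C=CBr | starting material
3 | pent-4-en-2-yn-1-ol | C=CC#CCO | intermediate
4 | sodium 2,2-bis(2-methoxyethoxy)-3-vinyl-2,5-dihydro-1,2-oxaaluminol-2-uide (cyclic alkenylalanate, Al on C3 cis to CH2O) | [Na+].C=CC1=CCO[Al-]1(OCCOC)OCCOC | intermediate (not isolated)
5 | (2Z)-3-iodopenta-2,4-dien-1-ol | C=C/C(I)=C/CO | intermediate
6 | 4-hydroxyphenylboronic acid | OB(O)c1ccc(O)cc1 | starting material
7 | (2Z)-3-(4-hydroxyphenyl)penta-2,4-dien-1-ol | C=C/C(=C/CO)c1ccc(O)cc1 | intermediate
8 | tert-butyl({(2Z)-3-[4-(TBSO)phenyl]penta-2,4-dien-1-yl}oxy)dimethylsilane | C=C/C(=C/CO[Si](C)(C)C(C)(C)C)c1ccc(O[Si](C)(C)C(C)(C)C)cc1 | intermediate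
9 | (S)-4-benzyl-1,3-oxazolidin-2-one | O=C1N[C@@H](Cc2ccccc2)CO1 | starting material
10 | (S)-3-acryloyl-4-benzyl-1,3-oxazolidin-2-one | C=CC(=O)N1[C@@H](Cc2ccccc2)COC1=O | intermediate
11 | (4S)-4-benzyl-3-{[(1S,5S)-4-[4-(TBSO)phenyl]-5-[(TBSO)methyl]cyclohex-3-en-1-yl]carbonyl}-1,3-oxazolidin-2-one | O=C(N1[C@@H](Cc2ccccc2)COC1=O)[C@@H]1C[C@H](CO[Si](C)(C)C(C)(C)C)C(c2ccc(O[Si](C)(C)C(C)(C)C)cc2)=CC1 | intermediate
12 | (1S,5S)-4-[4-(TBSO)phenyl]-5-[(TBSO)methyl]-N-methoxy-N-methylcyclohex-3-ene-1-carboxamide | CON(C)C(=O)[C@@H]1C[C@H](CO[Si](C)(C)C(C)(C)C)C(c2ccc(O[Si](C)(C)C(C)(C)C)cc2)=CC1 | intermediate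
13 | (4-bromophenoxy)(tert-butyl)dimethylsilane | CC(C)(C)[Si](C)(C)Oc1ccc(Br)cc1 | starting material
14 | [4-(TBSO)phenyl]magnesium bromide | CC(C)(C)[Si](C)(C)Oc1ccc([Mg]Br)cc1 | intermediate (not isolated)
15 | [4-(TBSO)phenyl]{(1S,5S)-4-[4-(TBSO)phenyl]-5-[(TBSO)methyl]cyclohex-3-en-1-yl}methanone | O=C(c1ccc(O[Si](C)(C)C(C)(C)C)cc1)[C@@H]1C[C@H](CO[Si](C)(C)C(C)(C)C)C(c2ccc(O[Si](C)(C)C(C)(C)C)cc2)=CC1 | intermediate
16 | (1S,5S)-2,6-bis[4-(TBSO)phenyl]-3-oxabicyclo[3.3.1]nona-2,6-dien-3-ium trifluoromethanesulfonate | CC(C)(C)[Si](C)(C)Oc1ccc(cc1)C1=[O+]C[C@H]2C[C@@H]1CC=C2c1ccc(O[Si](C)(C)C(C)(C)C)cc1.[O-]S(=O)(=O)C(F)(F)F | intermediate (not isolated)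
17 | (1S,2R,5S)-2,6-bis[4-(TBSO)phenyl]-3-oxabicyclo[3.3.1]non-6-ene | CC(C)(C)[Si](C)(C)Oc1ccc(cc1)[C@@H]1OC[C@H]2C[C@@H]1CC=C2c1ccc(O[Si](C)(C)C(C)(C)C)cc1 | intermediate
18 | secondary ozonide of 17 (1,2,4-trioxolane across the former C6=C7 bond; diastereomers at the two ozonide carbons) | CC(C)(C)[Si](C)(C)Oc1ccc(cc1)[C@@H]1OC[C@H]2C[C@@H]1CC1OOC2(O1)c1ccc(O[Si](C)(C)C(C)(C)C)cc1 | intermediate (not isolated)
19 | 2-{(2R,3R,5R)-5-[4-(TBSO)benzoyl]-2-[4-(TBSO)phenyl]oxan-3-yl}acetaldehyde | CC(C)(C)[Si](C)(C)Oc1ccc(cc1)[C@@H]1OC[C@@H](C[C@@H]1CC=O)C(=O)c1ccc(O[Si](C)(C)C(C)(C)C)cc1 | intermediate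
20 | [4-(TBSO)phenyl]{(3R,5R,6R)-6-[4-(TBSO)phenyl]-5-[(2E)-3-iodoprop-2-en-1-yl]oxan-3-yl}methanone | CC(C)(C)[Si](C)(C)Oc1ccc(cc1)[C@@H]1OC[C@@H](C[C@@H]1C/C=C/I)C(=O)c1ccc(O[Si](C)(C)C(C)(C)C)cc1 | intermediate
21 | (R)-[4-(TBSO)phenyl]{(3R,5R,6R)-6-[4-(TBSO)phenyl]-5-[(2E)-3-iodoprop-2-en-1-yl]oxan-3-yl}methanol | CC(C)(C)[Si](C)(C)Oc1ccc(cc1)[C@@H]1OC[C@@H](C[C@@H]1C/C=C/I)[C@@H](O)c1ccc(O[Si](C)(C)C(C)(C)C)cc1 | intermediate
22 | 4-[(1E)-3-{(2R,3S,5R)-5-[(R)-hydroxy(4-TBSO-phenyl)methyl]-2-(4-TBSO-phenyl)oxan-3-yl}prop-1-en-1-yl]phenol | CC(C)(C)[Si](C)(C)Oc1ccc(cc1)[C@@H]1OC[C@@H](C[C@@H]1C/C=C/c1ccc(O)cc1)[C@@H](O)c1ccc(O[Si](C)(C)C(C)(C)C)cc1 | intermediate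
23 | 4-[(1E)-3-{(2R,3S,5R)-5-[(R)-hydroxy(4-hydroxyphenyl)methyl]-2-(4-hydroxyphenyl)oxan-3-yl}prop-1-en-1-yl]phenol | Oc1ccc(cc1)[C@@H]1OC[C@@H](C[C@@H]1C/C=C/c1ccc(O)cc1)[C@@H](O)c1ccc(O)cc1 | target

## Step count and least certain steps

Total step count: 14. Longest linear sequence: 13 steps (1/2 → 3 → 5 → 7 → 8 → 11 → 12 → 15 → 17 → 19 → 20 → 21 → 22 → 23); step 5 is the only step off this line.

**Step 6 (key step).** The most likely failure is consumption of the diene by the Lewis acid before it can cycloadd. The allylic silyl ether is activated by both the aryl and the vinyl group and can ionise, and the electron-rich 2-aryl diene can oligomerise cationically. A second risk is leakage of regiochemistry, because the cis CH2OSi group twists the aryl ring out of the diene plane and weakens the donor effect that directs bonding. The fallback sets out from 8 and replaces auxiliary control and stoichiometric aluminium by a catalytic, milder cationic Lewis acid. Commercial 3-acryloyl-1,3-oxazolidin-2-one and a catalytic amount of the Cu(SbF6)2 complex of 2,2'-isopropylidenebis[(4R)-4-tert-butyl-2-oxazoline] in CH2Cl2 are used; in the square-planar chelate the tert-butyl group should cover the Cα-re face. This should give 3-{[(1S,5S)-4-[4-(TBSO)phenyl]-5-[(TBSO)methyl]cyclohex-3-en-1-yl]carbonyl}-1,3-oxazolidin-2-one F1, which is transaminated as in step 7 and comes back to the route at 12.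

**Step 9.** The most likely failure is plain hydride reduction of the activated aryl ketone, or its complete deoxygenation, outrunning ring closure. The bulky silyl ether oxygen is a weak nucleophile and the diaxial conformer needed for closure is not the ground state. Adventitious acid could also cause ionic hydrogenation of the electron-rich aryl alkene. The fallback sets out from 15. Pyridinium p-toluenesulfonate in MeOH removes the primary alkyl silyl ether selectively (aryl silyl ethers are the more acid-stable) to give [4-(TBSO)phenyl]{(1S,5S)-4-[4-(TBSO)phenyl]-5-(hydroxymethyl)cyclohex-3-en-1-yl}methanone F2, which sits in equilibrium with its bicyclic hemiketal. Et3SiH/BF3·OEt2 at −78 °C then reduces the preformed hemiketal through the same oxocarbenium ion and comes back at 17.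

**Step 11.** The most likely failure is incomplete E selectivity in the elimination from the chromium alkoxide, which is less reliable for α-unbranched aldehydes, together with slow erosion of the C5 centre if the keto aldehyde is kept long in contact with the chromium salts. The fallback sets out from 19 and reverses the coupling roles. CrCl2/LiI with 2-(dichloromethyl)-4,4,5,5-tetramethyl-1,3,2-dioxaborolane in THF should give the (E)-alkenylboronate [4-(TBSO)phenyl]{(3R,5S,6R)-6-[4-(TBSO)phenyl]-5-[(2E)-3-(4,4,5,5-tetramethyl-1,3,2-dioxaborolan-2-yl)prop-2-en-1-yl]oxan-3-yl}methanone F3, a reagent class with a stronger E preference. Reduction as in step 12 gives the carbinol (R)-[4-(TBSO)phenyl]{(3R,5S,6R)-6-[4-(TBSO)phenyl]-5-[(2E)-3-(4,4,5,5-tetramethyl-1,3,2-dioxaborolan-2-yl)prop-2-en-1-yl]oxan-3-yl}methanol F4. Suzuki–Miyaura coupling of F4 with 4-iodophenol (PdCl2(dppf), K3PO4, THF/H2O) comes back at 22.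

**Step 12.** The most likely failure is poor facial selectivity. The hindered, electron-rich aryl ketone may react slowly with the catalyst–borane complex, so that uncatalysed reduction competes, and the resident C5 centre may oppose the catalyst. The fallback sets out from 20 and gives up reagent control in favour of separation and recycling. NaBH4/CeCl3 in MeOH/THF at −78 °C reduces 20 to 21 and its carbinol epimer (S)-[4-(TBSO)phenyl]{(3R,5R,6R)-6-[4-(TBSO)phenyl]-5-[(2E)-3-iodoprop-2-en-1-yl]oxan-3-yl}methanol F5. The epimers are separated and F5 is re-oxidised with Dess–Martin periodinane to 20 for another pass. The sequence comes back to the route at 21.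

## Further compounds

F1 | step 6 | 3-{[(1S,5S)-4-[4-(TBSO)phenyl]-5-[(TBSO)methyl]cyclohex-3-en-1-yl]carbonyl}-1,3-oxazolidin-2-one | O=C(N1CCOC1=O)[C@@H]1C[C@H](CO[Si](C)(C)C(C)(C)C)C(c2ccc(O[Si](C)(C)C(C)(C)C)cc2)=CC1
F2 | step 9 | [4-(TBSO)phenyl]{(1S,5S)-4-[4-(TBSO)phenyl]-5-(hydroxymethyl)cyclohex-3-en-1-yl}methanone | O=C(c1ccc(O[Si](C)(C)C(C)(C)C)cc1)[C@@H]1C[C@H](CO)C(c2ccc(O[Si](C)(C)C(C)(C)C)cc2)=CC1
F3 | step 11 | [4-(TBSO)phenyl]{(3R,5S,6R)-6-[4-(TBSO)phenyl]-5-[(2E)-3-(4,4,5,5-tetramethyl-1,3,2-dioxaborolan-2-yl)prop-2-en-1-yl]oxan-3-yl}methanone | CC(C)(C)[Si](C)(C)Oc1ccc(cc1)[C@@H]1OC[C@@H](C[C@@H]1C/C=C/B1OC(C)(C)C(C)(C)O1)C(=O)c1ccc(O[Si](C)(C)C(C)(C)C)cc1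
F4 | step 11 | (R)-[4-(TBSO)phenyl]{(3R,5S,6R)-6-[4-(TBSO)phenyl]-5-[(2E)-3-(4,4,5,5-tetramethyl-1,3,2-dioxaborolan-2-yl)prop-2-en-1-yl]oxan-3-yl}methanol | CC(C)(C)[Si](C)(C)Oc1ccc(cc1)[C@@H]1OC[C@@H](C[C@@H]1C/C=C/B1OC(C)(C)C(C)(C)O1)[C@@H](O)c1ccc(O[Si](C)(C)C(C)(C)C)cc1
F5 | step 12 | (S)-[4-(TBSO)phenyl]{(3R,5R,6R)-6-[4-(TBSO)phenyl]-5-[(2E)-3-iodoprop-2-en-1-yl]oxan-3-yl}methanol | CC(C)(C)[Si](C)(C)Oc1ccc(cc1)[C@@H]1OC[C@@H](C[C@@H]1C/C=C/I)[C@H](O)c1ccc(O[Si](C)(C)C(C)(C)C)cc1
A1 | alternative 1 | dimethyl 2-{all-cis-2-[4-(TBSO)phenyl]-5-[(TBSO)(4-TBSO-phenyl)methyl]oxan-3-yl}malonate | COC(=O)C(C(=O)OC)[C@H]1C[C@@H]([C@@H](O[Si](C)(C)C(C)(C)C)c2ccc(O[Si](C)(C)C(C)(C)C)cc2)CO[C@H]1c1ccc(O[Si](C)(C)C(C)(C)C)cc1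
A2 | alternative 2 | cis-2-[4-(TBSO)phenyl]-5-(benzyloxymethyl)-3-[2-(TBSO)ethyl]-2,3-dihydro-4H-pyran-4-one | O=C1C(COCc2ccccc2)=CO[C@@H](c2ccc(O[Si](C)(C)C(C)(C)C)cc2)[C@H]1CCO[Si](C)(C)C(C)(C)C
A3 | alternative 3 | 2-[4-(TBSO)phenyl]-6-hydroxy-5-[(triisopropylsilyloxy)methyl]-2H-pyran-3(6H)-one (C6 anomers) | O=C1C=C(CO[Si](C(C)C)(C(C)C)C(C)C)C(O)O[C@H]1c1ccc(O[Si](C)(C)C(C)(C)C)cc1
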